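## The problem

Monomethyl lithospermate (27) is a trans-2-aryl-2,3-dihydro-1-benzofuran-3-carboxylate. Its benzo ring (ring A) carries four contiguous substituents: O1 on C7a, a hydroxyl on C7, the ring carbon C3 on C3a and, on C4, an (E)-propenoate that acylates the hydroxyl of (R)-3-(3,4-dihydroxyphenyl)lactic acid.

There are three stereocentres. C2 and C3 (both S, trans) are neighbours, and trans is the more stable arrangement, so a fixed C2 can hold or restore C3. The lactate centre is too remote to control or be controlled by them and is best bought.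

The fragile points are these:
- C3–H is α to an ester and benzylic, with the phenoxide O1 as a β-leaving group, so base can epimerise C3 or open the ring.
- C2–O1 is a benzylic ether of an electron-rich arene and can ionise under strong acid.
- The five phenols are easily oxidised, and the alkenoate rules out hydrogenation and hard nucleophiles.
- One methyl ester must remain beside one free acid.

Regioselective substitution of a ready-made arene with this pattern is awkward. The enabling feature is that C7a, C3a, C3, C2 and O1 are the carbonyl carbon, α-carbon, β-carbon, γ-carbon and ring oxygen of a trans-γ-aryl paraconic ester. With an alkylidene group on the α-carbon, the enol silyl ether of that lactone is a vinylketene acetal that already holds C7a, C3a, C4 and C5, so only C6 and C7 remain to be added, as an alkyne, and the arene is assembled, not substituted.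

## Retrosynthesis

**27 ⇒ 26.** Six O–benzyl bonds are cut (five aryl ethers, one ester). Benzyl is chosen because BCl3 with pentamethylbenzene removes all six at low temperature without hydrogen, base or water, which the alkene, the methyl ester and C3–H require. Methyl ethers would need far harsher cleavage, and silyl ethers would not survive the carbonate steps. The forward step must leave the methyl ester and the C2–O1 bond alone.

**26 ⇒ 21 + 25.** The Cα=Cβ bond of the propenoate is cut (Knoevenagel–Doebner condensation). The neighbouring cuts are a Heck coupling at a C4 halide or acylation of the lactate hydroxyl by a cinnamic acid. This cut is preferred because C4 then only needs a formyl group, and that carbon can travel through the whole synthesis as an acetal. Aldehyde 21 and malonic half-ester 25 are of similar size, so the route is convergent. The forward step must give the E alkene under bases too weak to disturb C3.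

**25 ⇒ 23 + 24, and 23 ⇒ 22.** The malonyl C–O bond is cut back to alcohol 23 and Meldrum's acid (24). Compound 23 is the tribenzyl derivative of the natural (R)-hydroxy acid salt 22. No stereocentre is made, only kept.

**21 ⇒ 20 ⇒ 19 ⇒ 17.** These are functional-group changes on ring A: formyl from the dimethyl acetal, the benzyl ether from the phenol, and the phenol from an acetyl group by Baeyer–Villiger oxidation. The C7 oxygen is traced to an acyl group on purpose. An acyl group is what makes an alkyne a dienophile and what fixes the regiochemistry of the ring construction.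

**17 ⇒ 14 + 15.** C5–C6 and C7–C7a are cut, which takes ring A apart into vinylketene acetal 14 and but-3-yn-2-one (15). The alternative is to substitute a catechol-derived arene at four adjacent positions, which meets the regiochemical problem head-on. Here every substituent position is dictated by the polarity of the two partners. The precursor 14 has no arene in the bicyclic core at all and already carries both stereocentres. The forward reaction must be regioselective (acetyl next to O1) and must aromatise by loss of silanol, not by ring opening.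

**14 ⇒ 13 ⇒ 12 ⇒ 10.** The O–Si bond is cut back to α-alkylidene lactone 13, the methyl ester to acid 12, and the acid to imide 10. Enol silylation has to take a γ-hydrogen of the methyl group and leave C3–H alone.

**10 ⇒ 6 + 7.** The C2–C3 bond (aldol) and the O1–C7a bond (lactonisation) are cut. An auxiliary-controlled syn-aldol sets both stereocentres at once, and a syn aldol adduct can only close to the trans lactone. The aldehyde 7 is commercial. The forward step must react at the α-carbon of a dienolate and with high facial control.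

**6 ⇒ 3 + 4, and 3 ⇒ 1 + 2.** The N-acyl bond is cut to half-ester 3 and oxazolidinone 4. The C3a=C4 bond is cut by a Stobbe condensation of dimethyl succinate (1) with 1,1-dimethoxyacetone (2). This delivers, in one step, the alkylidene succinate with the acid and ester already differentiated in the way the aldol and lactonisation need.

## Roads not taken

**Alternative 1:** The cut is at C3–C3a and O1–C2. Going forward, Ag2O oxidises two phenols: methyl caffeate monobenzyl ether A2 and the rosmarinate A3, whose 3-hydroxyl is free. The β-carbon of the A2 radical must bond to the ring carbon of A3 that lies between the hydroxyl and the side chain, and the phenol then adds to the quinone methide to give A1.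

- Merits: it is by far the shortest road, the whole skeleton appears in one step from two cinnamates, and the trans ring fusion is the normal outcome of quinone methide capture.
- Weak points: two different phenols give homo- and cross-coupled products. The coupling site required on A3 is the hindered position ortho to both the hydroxyl and the side chain, while the para position is freer. The only stereochemical bias is the remote lactate centre, so A1 should form together with its (2R,3R) diastereomer and need separation.
- Comparison: on step count Alternative 1 is clearly better. The chosen plan sets against it auxiliary-controlled C2 and C3 and a ring A whose substitution pattern cannot come out otherwise.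

**Alternative 2:** The cut is at C3–C3a, made by ring contraction. Going forward, PhI(OAc)2 and H2SO4 in HC(OMe)3 convert the (2S)-flavanone A5 into its enol ether, trivalent iodine adds to C3, and the ring A carbon migrates from the ketal carbon to C3 with loss of PhI, giving ester A4.

- Merits: the C7 oxygen and a C4 bromide come from a simple arene, the trans product follows from migration anti to the iodine, and the bromide allows a direct Heck coupling with an acrylate of the lactate. The road is shorter than the chosen one and needs no Baeyer–Villiger step.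
- Weak points: 2-arylchromanones racemise by ring opening to the chalcone, and an electron-rich 2-aryl group under strong acid makes this worse. The benzyloxy-substituted rings are exposed to an oxidant. The peri bromine crowds the carbonyl and lowers the migratory aptitude of the aryl carbon.
- Comparison: the chosen plan is longer. It sets against this two centres that are never in equilibrium with an open-chain form, and no strong acid or oxidant before the arene is complete.

**Alternative 3:** The cut is at C3a–C7a and C6–C7. Going forward, Ph3PAuNTf2 activates the ethynyl ether of A7, furan C2 attacks the oxygen-bearing alkyne carbon, and the opened furan recloses through an arene oxide to the phenol A6.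

- Merits: both fused rings and the free C7 hydroxyl arise in one catalytic, atom-economical step, with the two stereocentres as spectators. In this respect it is better than the chosen plan, which needs three further steps to turn acetyl into benzyloxy.
- Weak points: A7 is a secondary benzylic ethynyl ether β to an ester. The usual ways of making ethynyl ethers use strong base, which would eliminate the alkoxide to a cinnamate. Such ethers also fragment thermally to ketenes. The regiochemistry of arene oxide opening is not secured by the substrate.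
- Comparison: the chosen plan sets against the longer post-annulation sequence a diene precursor made under mild conditions and a dienophile that is a stable commercial liquid.

Key step: step 7

Assumption: sodium (R)-3-(3,4-dihydroxyphenyl)lactate (22) is treated as a purchasable salt.

Assumption: compounds 3 to 13 are carried as mixtures of alkene isomers, because step 6 converts either isomer into the same terminal diene.

## Route

Step 1
Reactants: 1 dimethyl succinate; 2 1,1-dimethoxyacetone
Product: 3 (E/Z)-5,5-dimethoxy-3-(methoxycarbonyl)-4-methylpent-3-enoic acid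
Conditions: KOt-Bu, t-BuOH, 0 °C → rt; aq. HCl
Reagents that add atoms: none
Why: Stobbe condensation: the succinate enolate adds to the ketone, the alkoxide closes a γ-lactone on the distal ester, and E1cB opening gives the alkylidene succinate in which the CH2CO2H arm is the free acid and the ester sits on the alkene carbon.

Step 2
Reactants: 3 (E/Z)-5,5-dimethoxy-3-(methoxycarbonyl)-4-methylpent-3-enoic acid; 4 (S)-4-benzyl-2-oxazolidinone
Product: 6 (4S)-4-benzyl-3-[(E/Z)-5,5-dimethoxy-3-(methoxycarbonyl)-4-methylpent-3-enoyl]-1,3-oxazolidin-2-one, via mixed pivalic anhydride 5 (not isolated)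
Conditions: PivCl, Et3N, THF, −20 °C; then 4, LiCl, −20 °C → rt
Reagents that add atoms: none
Why: N-acylation of the oxazolidinone by a mixed anhydride, activated by LiCl; no strong base is present, so the double bond should not move into conjugation with the imide.

Step 3
Reactants: 6 (4S)-4-benzyl-3-[(E/Z)-5,5-dimethoxy-3-(methoxycarbonyl)-4-methylpent-3-enoyl]-1,3-oxazolidin-2-one; 7 3,4-bis(benzyloxy)benzaldehyde
Product: 10 (4S)-4-benzyl-3-{[(2S,3S)-2-[3,4-bis(benzyloxy)phenyl]-4-(1,1-dimethoxypropan-2-ylidene)-5-oxooxolan-3-yl]carbonyl}-1,3-oxazolidin-2-one, via dibutylboron (Z)-enolate 8 (not isolated), via syn-aldol adduct 9 (not isolated)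
Conditions: Bu2BOTf, i-Pr2NEt, CH2Cl2, 0 °C; 7, −78 → 0 °C; pH 7 buffer, MeOH, H2O2; crude, then PPTS (cat.), PhMe, 60 °C
Reagents that add atoms: none
Why: Evans syn-aldol: the (Z)-boron enolate 8 reacts at its α-carbon through a Zimmerman–Traxler chair in which the benzyl group of the auxiliary blocks one face, which should set both new centres as S (the α-carbon becomes C3 and the carbinol carbon C2 of the benzofuran). Acid-catalysed attack of the new hydroxyl on the conjugated methyl ester (5-exo-trig lactonisation) closes the ring, and a syn adduct can only give the trans-2,3-disubstituted lactone.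

Step 4
Reactants: 10 (4S)-4-benzyl-3-{[(2S,3S)-2-[3,4-bis(benzyloxy)phenyl]-4-(1,1-dimethoxypropan-2-ylidene)-5-oxooxolan-3-yl]carbonyl}-1,3-oxazolidin-2-one
Product: 12 (2S,3S)-2-[3,4-bis(benzyloxy)phenyl]-4-(1,1-dimethoxypropan-2-ylidene)-5-oxooxolane-3-carboxylic acid, via peroxy acid 11 (not isolated)
Conditions: LiOH, H2O2, THF/H2O, 0 °C; Na2SO3; HCl to pH 3
Reagents that add atoms: hydrogen peroxide, OO
Why: Hydroperoxide is a weakly basic α-effect nucleophile that attacks the exocyclic imide carbonyl in preference to the ring carbonyls and to C3–H; sulfite reduces peracid 11 to the acid, a lactone opened in base recloses on acidification, and the auxiliary is recovered.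

Step 5
Reactants: 12 (2S,3S)-2-[3,4-bis(benzyloxy)phenyl]-4-(1,1-dimethoxypropan-2-ylidene)-5-oxooxolane-3-carboxylic acid
Product: 13 methyl (2S,3S)-2-[3,4-bis(benzyloxy)phenyl]-4-(1,1-dimethoxypropan-2-ylidene)-5-oxooxolane-3-carboxylate
Conditions: TMSCHN2, PhMe/MeOH, 0 °C
Reagents that add atoms: (trimethylsilyl)diazomethane, C[Si](C)(C)C=[N+]=[N-]
Why: O-Methylation of the carboxylic acid by a diazoalkane under neutral conditions, which leaves the acetal, the lactone and the acidic C3–H untouched.

Step 6
Reactants: 13 methyl (2S,3S)-2-[3,4-bis(benzyloxy)phenyl]-4-(1,1-dimethoxypropan-2-ylidene)-5-oxooxolane-3-carboxylate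
Product: 14 methyl (2S,3S)-2-[3,4-bis(benzyloxy)phenyl]-5-(tert-butyldimethylsilyloxy)-4-(3,3-dimethoxyprop-1-en-2-yl)-2,3-dihydrofuran-3-carboxylate
Conditions: TBSOTf, Et3N, CH2Cl2, −78 → 0 °C
Reagents that add atoms: tert-butyldimethylsilyl trifluoromethanesulfonate, CC(C)(C)[Si](C)(C)OS(=O)(=O)C(F)(F)F
Why: Vinylogous soft enolisation: the silyl triflate adds to the conjugated lactone carbonyl, the most basic oxygen, and Et3N removes a proton from the γ-methyl group of the silyloxycarbenium ion, so both alkene isomers give the same 2-silyloxy diene. C3–H is cross-conjugated to the activated carbonyl and the acetal methine is tertiary and shielded, so neither should compete, and both stereocentres are untouched.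

Step 7
Reactants: 14 methyl (2S,3S)-2-[3,4-bis(benzyloxy)phenyl]-5-(tert-butyldimethylsilyloxy)-4-(3,3-dimethoxyprop-1-en-2-yl)-2,3-dihydrofuran-3-carboxylate; 15 but-3-yn-2-one
Product: 17 methyl (2S,3S)-7-acetyl-2-[3,4-bis(benzyloxy)phenyl]-4-(dimethoxymethyl)-2,3-dihydro-1-benzofuran-3-carboxylate, via cyclohexa-1,4-diene cycloadduct 16 (not isolated)
Conditions: 15, PhMe, 80 °C; then PPTS (cat.), rt
Reagents that add atoms: none
Why: Normal-demand Diels–Alder reaction between vinylketene acetal 14, whose HOMO is raised by the two oxygens on the future C7a, and ynone 15; the closest known type is the benzannulation of 1-alkoxy-1-silyloxy-1,3-dienes with acetylenic ketones. The six-membered ring closes by [4+2] cycloaddition, with C5–C6 and C7–C7a formed in one operation (concerted but asynchronous, or conjugate addition followed by collapse of the allenolate onto the oxocarbenium carbon; both lead to 16). The selectivity needed is regiochemical: the largest HOMO coefficient lies on the terminal methylene (future C5), which bonds to the unsubstituted β-carbon of the ynone, so the acetyl group must end on C7 next to O1. In 16 the silyloxy group on C7a is pseudo-axial, aligned with both flanking π bonds and antiperiplanar to a lone pair on O1, whereas the C7a–O1 bond lies near the ring plane; ionisation to the cyclic oxocarbenium ion and loss of H from C5 (a 1,4-elimination of t-BuMe2SiOH) is therefore favoured over ring opening and leaves O1 in place. No lasting stereocentre is created, since C7a is transient; C2 and C3 are spectators under these neutral conditions, and C3–H has no sigmatropic path into the diene. The acetal and the benzyl ethers are inert.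

Step 8
Reactants: 17 methyl (2S,3S)-7-acetyl-2-[3,4-bis(benzyloxy)phenyl]-4-(dimethoxymethyl)-2,3-dihydro-1-benzofuran-3-carboxylate
Product: 19 methyl (2S,3S)-2-[3,4-bis(benzyloxy)phenyl]-4-(dimethoxymethyl)-7-hydroxy-2,3-dihydro-1-benzofuran-3-carboxylate, via aryl acetate 18 (not isolated)
Conditions: mCPBA, NaHCO3, CH2Cl2, 0 °C → rt; crude, then K2CO3 (0.2 equiv), MeOH, 0 °C
Reagents that add atoms: 3-chloroperbenzoic acid, OOC(=O)c1cccc(Cl)c1
Why: Baeyer–Villiger oxidation: in the Criegee adduct the oxygen-substituted aryl group migrates in preference to methyl, and solid NaHCO3 keeps the medium neutral so that the acetal is not hydrolysed to an oxidisable aldehyde. Brief carbonate-catalysed methanolysis of aryl acetate 18 frees the phenol and cannot change the methyl ester.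

Step 9
Reactants: 19 methyl (2S,3S)-2-[3,4-bis(benzyloxy)phenyl]-4-(dimethoxymethyl)-7-hydroxy-2,3-dihydro-1-benzofuran-3-carboxylate
Product: 20 methyl (2S,3S)-7-(benzyloxy)-2-[3,4-bis(benzyloxy)phenyl]-4-(dimethoxymethyl)-2,3-dihydro-1-benzofuran-3-carboxylate
Conditions: BnBr, K2CO3, DMF, rt
Reagents that add atoms: benzyl bromide, BrCc1ccccc1
Why: Williamson ether synthesis on the phenoxide; K2CO3 at room temperature is too weak a base to remove C3–H, as is usual in phenol alkylations of 2-aryl-2,3-dihydrobenzofuran-3-carboxylates.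

Step 10
Reactants: 20 methyl (2S,3S)-7-(benzyloxy)-2-[3,4-bis(benzyloxy)phenyl]-4-(dimethoxymethyl)-2,3-dihydro-1-benzofuran-3-carboxylate
Product: 21 methyl (2S,3S)-7-(benzyloxy)-2-[3,4-bis(benzyloxy)phenyl]-4-formyl-2,3-dihydro-1-benzofuran-3-carboxylate
Conditions: 1 M HCl, THF, rt
Reagents that add atoms: water, O
Why: Acid hydrolysis of an aryl dimethyl acetal, assisted by the para benzyloxy group; dilute acid at room temperature should neither ionise the C2–O1 bond nor cleave benzyl ethers.

Step 11
Reactants: 22 sodium (2R)-3-(3,4-dihydroxyphenyl)-2-hydroxypropanoate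
Product: 23 benzyl (2R)-3-[3,4-bis(benzyloxy)phenyl]-2-hydroxypropanoate
Conditions: BnBr, K2CO3, DMF, rt
Reagents that add atoms: benzyl bromide, BrCc1ccccc1
Why: Carbonate-mediated O-alkylation of the carboxylate and both phenols; the secondary hydroxyl is not deprotonated by K2CO3 and stays free, and the α-hydroxy ester centre is not epimerised.

Step 12
Reactants: 23 benzyl (2R)-3-[3,4-bis(benzyloxy)phenyl]-2-hydroxypropanoate; 24 Meldrum's acid (2,2-dimethyl-1,3-dioxane-4,6-dione)
Product: 25 3-{[(2R)-1-(benzyloxy)-3-[3,4-bis(benzyloxy)phenyl]-1-oxopropan-2-yl]oxy}-3-oxopropanoic acid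
Conditions: PhMe, 100 °C
Reagents that add atoms: none
Why: Thermal alcoholysis of Meldrum's acid with loss of acetone gives the malonic acid monoester under neutral conditions, so the stereocentre is safe.

Step 13
Reactants: 21 methyl (2S,3S)-7-(benzyloxy)-2-[3,4-bis(benzyloxy)phenyl]-4-formyl-2,3-dihydro-1-benzofuran-3-carboxylate; 25 3-{[(2R)-1-(benzyloxy)-3-[3,4-bis(benzyloxy)phenyl]-1-oxopropan-2-yl]oxy}-3-oxopropanoic acid
Product: 26 methyl (2S,3S)-7-(benzyloxy)-4-[(1E)-3-{[(2R)-1-(benzyloxy)-3-[3,4-bis(benzyloxy)phenyl]-1-oxopropan-2-yl]oxy}-3-oxoprop-1-en-1-yl]-2-[3,4-bis(benzyloxy)phenyl]-2,3-dihydro-1-benzofuran-3-carboxylate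
Conditions: piperidine (cat.), pyridine, 50 °C
Reagents that add atoms: none
Why: Knoevenagel–Doebner condensation: the iminium ion of the aldehyde is attacked by the malonic half-ester and decarboxylative elimination gives the (E)-propenoate directly. The amine bases are weak and the temperature moderate, so C3 should keep its configuration, and trans is in any case the favoured arrangement.

Step 14
Reactants: 26 methyl (2S,3S)-7-(benzyloxy)-4-[(1E)-3-{[(2R)-1-(benzyloxy)-3-[3,4-bis(benzyloxy)phenyl]-1-oxopropan-2-yl]oxy}-3-oxoprop-1-en-1-yl]-2-[3,4-bis(benzyloxy)phenyl]-2,3-dihydro-1-benzofuran-3-carboxylate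
Product: 27 monomethyl lithospermate, (2R)-3-(3,4-dihydroxyphenyl)-2-{[(2E)-3-[(2S,3S)-2-(3,4-dihydroxyphenyl)-7-hydroxy-3-(methoxycarbonyl)-2,3-dihydro-1-benzofuran-4-yl]prop-2-enoyl]oxy}propanoic acid
Conditions: BCl3, C6HMe5, CH2Cl2, −78 °C; MeOH quench
Reagents that add atoms: none
Why: Lewis-acid debenzylation: BCl3 cleaves the five aryl benzyl ethers and the benzyl ester, and pentamethylbenzene traps the benzyl cations by Friedel–Crafts alkylation, so no hydrogen, base or water is needed. At −78 °C the methyl ester, the alkenoate and the alkene should remain.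

## Compound list

1 | dimethyl succinate | COC(=O)CCC(=O)OC | starting material
2 | 1,1-dimethoxyacetone | CC(=O)C(OC)OC | starting material
3 | (E/Z)-5,5-dimethoxy-3-(methoxycarbonyl)-4-methylpent-3-enoic acid | COC(=O)C(CC(=O)O)=C(C)C(OC)OC | intermediate
4 | (S)-4-benzyl-2-oxazolidinone | O=C1N[C@@H](Cc2ccccc2)CO1 | starting material
5 | (E/Z)-5,5-dimethoxy-3-(methoxycarbonyl)-4-methylpent-3-enoic pivalic anhydride | COC(=O)C(CC(=O)OC(=O)C(C)(C)C)=C(C)C(OC)OC | intermediate (not isolated)
6 | (4S)-4-benzyl-3-[(E/Z)-5,5-dimethoxy-3-(methoxycarbonyl)-4-methylpent-3-enoyl]-1,3-oxazolidin-2-one | COC(=O)C(CC(=O)N1C(=O)OC[C@@H]1Cc1ccccc1)=C(C)C(OC)OC | intermediate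
7 | 3,4-bis(benzyloxy)benzaldehyde | O=Cc1ccc(OCc2ccccc2)c(OCc2ccccc2)c1 | starting material
8 | dibutylboron (Z)-enolate of 6 | CCCCB(CCCC)O/C(=C\C(C(=O)OC)=C(C)C(OC)OC)N1C(=O)OC[C@@H]1Cc1ccccc1 | intermediate (not isolated)
9 | (4S)-4-benzyl-3-{(2S)-2-[(S)-[3,4-bis(benzyloxy)phenyl](hydroxy)methyl]-5,5-dimethoxy-3-(methoxycarbonyl)-4-methylpent-3-enoyl}-1,3-oxazolidin-2-one | COC(=O)C(=C(C)C(OC)OC)[C@H](C(=O)N1C(=O)OC[C@@H]1Cc1ccccc1)[C@H](O)c1ccc(OCc2ccccc2)c(OCc2ccccc2)c1 | intermediate (not isolated)
10 | (4S)-4-benzyl-3-{[(2S,3S)-2-[3,4-bis(benzyloxy)phenyl]-4-(1,1-dimethoxypropan-2-ylidene)-5-oxooxolan-3-yl]carbonyl}-1,3-oxazolidin-2-one | O=C(N1C(=O)OC[C@@H]1Cc1ccccc1)[C@H]1C(=C(C)C(OC)OC)C(=O)O[C@@H]1c1ccc(OCc2ccccc2)c(OCc2ccccc2)c1 | intermediate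
11 | (2S,3S)-2-[3,4-bis(benzyloxy)phenyl]-4-(1,1-dimethoxypropan-2-ylidene)-5-oxooxolane-3-carboperoxoic acid | OOC(=O)[C@H]1C(=C(C)C(OC)OC)C(=O)O[C@@H]1c1ccc(OCc2ccccc2)c(OCc2ccccc2)c1 | intermediate (not isolated)
12 | (2S,3S)-2-[3,4-bis(benzyloxy)phenyl]-4-(1,1-dimethoxypropan-2-ylidene)-5-oxooxolane-3-carboxylic acid | OC(=O)[C@H]1C(=C(C)C(OC)OC)C(=O)O[C@@H]1c1ccc(OCc2ccccc2)c(OCc2ccccc2)c1 | intermediate
13 | methyl (2S,3S)-2-[3,4-bis(benzyloxy)phenyl]-4-(1,1-dimethoxypropan-2-ylidene)-5-oxooxolane-3-carboxylate | COC(=O)[C@H]1C(=C(C)C(OC)OC)C(=O)O[C@@H]1c1ccc(OCc2ccccc2)c(OCc2ccccc2)c1 | intermediate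
14 | methyl (2S,3S)-2-[3,4-bis(benzyloxy)phenyl]-5-(tert-butyldimethylsilyloxy)-4-(3,3-dimethoxyprop-1-en-2-yl)-2,3-dihydrofuran-3-carboxylate | COC(=O)[C@H]1C(C(=C)C(OC)OC)=C(O[Si](C)(C)C(C)(C)C)O[C@@H]1c1ccc(OCc2ccccc2)c(OCc2ccccc2)c1 | intermediate
15 | but-3-yn-2-one | CC(=O)C#C | starting material
16 | methyl (2S,3S)-7-acetyl-2-[3,4-bis(benzyloxy)phenyl]-7a-(tert-butyldimethylsilyloxy)-4-(dimethoxymethyl)-2,3,5,7a-tetrahydro-1-benzofuran-3-carboxylate (C7a not defined) | COC(=O)[C@H]1C2=C(C(OC)OC)CC=C(C(C)=O)C2(O[Si](C)(C)C(C)(C)C)O[C@@H]1c1ccc(OCc2ccccc2)c(OCc2ccccc2)c1 | intermediate (not isolated)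
17 | methyl (2S,3S)-7-acetyl-2-[3,4-bis(benzyloxy)phenyl]-4-(dimethoxymethyl)-2,3-dihydro-1-benzofuran-3-carboxylate | COC(=O)[C@H]1c2c(C(OC)OC)ccc(C(C)=O)c2O[C@@H]1c1ccc(OCc2ccccc2)c(OCc2ccccc2)c1 | intermediate
18 | methyl (2S,3S)-7-acetoxy-2-[3,4-bis(benzyloxy)phenyl]-4-(dimethoxymethyl)-2,3-dihydro-1-benzofuran-3-carboxylate | COC(=O)[C@H]1c2c(C(OC)OC)ccc(OC(C)=O)c2O[C@@H]1c1ccc(OCc2ccccc2)c(OCc2ccccc2)c1 | intermediate (not isolated)
19 | methyl (2S,3S)-2-[3,4-bis(benzyloxy)phenyl]-4-(dimethoxymethyl)-7-hydroxy-2,3-dihydro-1-benzofuran-3-carboxylate | COC(=O)[C@H]1c2c(C(OC)OC)ccc(O)c2O[C@@H]1c1ccc(OCc2ccccc2)c(OCc2ccccc2)c1 | intermediate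
20 | methyl (2S,3S)-7-(benzyloxy)-2-[3,4-bis(benzyloxy)phenyl]-4-(dimethoxymethyl)-2,3-dihydro-1-benzofuran-3-carboxylate | COC(=O)[C@H]1c2c(C(OC)OC)ccc(OCc3ccccc3)c2O[C@@H]1c1ccc(OCc2ccccc2)c(OCc2ccccc2)c1 | intermediate
21 | methyl (2S,3S)-7-(benzyloxy)-2-[3,4-bis(benzyloxy)phenyl]-4-formyl-2,3-dihydro-1-benzofuran-3-carboxylate | COC(=O)[C@H]1c2c(C=O)ccc(OCc3ccccc3)c2O[C@@H]1c1ccc(OCc2ccccc2)c(OCc2ccccc2)c1 | intermediate
22 | sodium (2R)-3-(3,4-dihydroxyphenyl)-2-hydroxypropanoate | [Na+].[O-]C(=O)[C@H](O)Cc1ccc(O)c(O)c1 | starting material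
23 | benzyl (2R)-3-[3,4-bis(benzyloxy)phenyl]-2-hydroxypropanoate | O=C(OCc1ccccc1)[C@H](O)Cc1ccc(OCc2ccccc2)c(OCc2ccccc2)c1 | intermediate
24 | Meldrum's acid (2,2-dimethyl-1,3-dioxane-4,6-dione) | CC1(C)OC(=O)CC(=O)O1 | starting material
25 | 3-{[(2R)-1-(benzyloxy)-3-[3,4-bis(benzyloxy)phenyl]-1-oxopropan-2-yl]oxy}-3-oxopropanoic acid | OC(=O)CC(=O)O[C@H](Cc1ccc(OCc2ccccc2)c(OCc2ccccc2)c1)C(=O)OCc1ccccc1 | intermediate
26 | hexabenzyl derivative of the target (five benzyl ethers and the benzyl ester; full name in step 13) | COC(=O)[C@H]1c2c(/C=C/C(=O)O[C@H](Cc3ccc(OCc4ccccc4)c(OCc4ccccc4)c3)C(=O)OCc3ccccc3)ccc(OCc3ccccc3)c2O[C@@H]1c1ccc(OCc2ccccc2)c(OCc2ccccc2)c1 | intermediate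
27 | monomethyl lithospermate | COC(=O)[C@H]1c2c(/C=C/C(=O)O[C@H](Cc3ccc(O)c(O)c3)C(=O)O)ccc(O)c2O[C@@H]1c1ccc(O)c(O)c1 | target

## Step count and least certain steps

Total: 14 steps. Longest linear sequence: 12 steps (steps 1 to 10, then 13 and 14); steps 11 and 12 form the side branch.

**Key step (step 7).** The ynone may act only as a Michael acceptor, with silyl transfer to the allenolate oxygen before the second bond forms, so that the ring does not close. The ketene acetal may also be hydrolysed by traces of water at the temperature an alkyne dienophile needs. Aromatisation could proceed by cleavage of the C7a–O1 bond instead of the C7a–OSi bond. The fallback replaces the alkyne by an alkene surrogate, which is the better dienophile and reacts at lower temperature with the same polarity. It sets out from 14, which is combined with 3-bromobut-3-en-2-one (PhMe, rt to 40 °C) to give methyl (2S,3S)-7-acetyl-2-[3,4-bis(benzyloxy)phenyl]-7-bromo-7a-(tert-butyldimethylsilyloxy)-4-(dimethoxymethyl)-2,3,5,6,7,7a-hexahydro-1-benzofuran-3-carboxylate F1. DBU in CH2Cl2 at 0 °C then removes HBr, and the resulting diene 16 loses silanol as in the main route, so the sequence returns at 17.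

**Step 6.** Proton removal could occur at C3 (α to the methyl ester), which would move the double bond into the ring and erase C3. It could also occur at the acetal methine, or the silyl triflate could ionise the acetal. The fallback sets out from acid 12 and uses anionic instead of Lewis-acidic enolisation. KHMDS (2 equiv) with TBSCl in THF/DMPU at −78 °C first forms the carboxylate, which shields C3–H in the way known for dianions of paraconic acids. It then forms the extended enolate, and silylation gives tert-butyldimethylsilyl (2S,3S)-2-[3,4-bis(benzyloxy)phenyl]-5-(tert-butyldimethylsilyloxy)-4-(3,3-dimethoxyprop-1-en-2-yl)-2,3-dihydrofuran-3-carboxylate F2. Cycloaddition of F2 with 15 as in step 7 and aqueous work-up give (2S,3S)-7-acetyl-2-[3,4-bis(benzyloxy)phenyl]-4-(dimethoxymethyl)-2,3-dihydro-1-benzofuran-3-carboxylic acid F3. Methylation of F3 with TMSCHN2 returns to the route at 17.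

**Step 8.** Aryl migration from an acetyl ketone with a single ortho oxygen may be slow, which leaves time for acetal hydrolysis and oxidation of the freed aldehyde. The fallback sets out from 14 and changes the acyl group to one that migrates its aryl partner far more readily. Cycloaddition with prop-2-ynal (PhMe, 60 °C) gives methyl (2S,3S)-2-[3,4-bis(benzyloxy)phenyl]-4-(dimethoxymethyl)-7-formyl-2,3-dihydro-1-benzofuran-3-carboxylate F4. Dakin-type oxidation with mCPBA/NaHCO3 gives methyl (2S,3S)-2-[3,4-bis(benzyloxy)phenyl]-4-(dimethoxymethyl)-7-(formyloxy)-2,3-dihydro-1-benzofuran-3-carboxylate F5. Methanolysis (K2CO3, MeOH, 0 °C) returns to the route at 19.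

**Step 13.** Epimerisation at C3, or ring opening by β-elimination of the phenoxide, could occur under amine base at 50 °C, and a hindered ortho-substituted aldehyde may condense slowly. The fallback is a base-free Wittig reaction and sets out from alcohol 23. Addition of 23 to (triphenylphosphoranylidene)ketene, Ph3P=C=C=O, in PhMe at 80 °C gives benzyl (2R)-3-[3,4-bis(benzyloxy)phenyl]-2-{[(triphenyl-λ5-phosphanylidene)acetyl]oxy}propanoate F6. This stabilised ylide reacts with aldehyde 21 in PhMe at 80 °C to give the (E)-alkene and returns to the route at 26.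

**Step 14.** The Lewis acid may ionise the C2–O1 benzylic ether, leading to epimerisation at C2 or ring opening, and the benzyl ester may cleave incompletely at the temperature the rest tolerates. The fallback removes all benzyl groups before the alkene exists, so that hydrogen can be used and no Lewis acid meets the dihydrobenzofuran.
- It sets out from 20: H2, Pd/C in EtOAc gives methyl (2S,3S)-2-(3,4-dihydroxyphenyl)-4-(dimethoxymethyl)-7-hydroxy-2,3-dihydro-1-benzofuran-3-carboxylate F7.
- Dilute HCl in THF gives methyl (2S,3S)-2-(3,4-dihydroxyphenyl)-4-formyl-7-hydroxy-2,3-dihydro-1-benzofuran-3-carboxylate F8.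
- Hydrogenolysis of 25 (H2, Pd/C, EtOAc) gives (2R)-2-[(carboxyacetyl)oxy]-3-(3,4-dihydroxyphenyl)propanoic acid F9.
- Knoevenagel–Doebner condensation of F8 with F9 (piperidine, pyridine, 50 °C, under argon), a reaction known to tolerate free hydroxybenzaldehydes, arrives directly at 27.

## Further compounds

F1 | step 7 | methyl (2S,3S)-7-acetyl-2-[3,4-bis(benzyloxy)phenyl]-7-bromo-7a-(tert-butyldimethylsilyloxy)-4-(dimethoxymethyl)-2,3,5,6,7,7a-hexahydro-1-benzofuran-3-carboxylate (C7 and C7a not defined) | COC(=O)[C@H]1C2=C(C(OC)OC)CCC(Br)(C(C)=O)C2(O[Si](C)(C)C(C)(C)C)O[C@@H]1c1ccc(OCc2ccccc2)c(OCc2ccccc2)c1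
F2 | step 6 | tert-butyldimethylsilyl (2S,3S)-2-[3,4-bis(benzyloxy)phenyl]-5-(tert-butyldimethylsilyloxy)-4-(3,3-dimethoxyprop-1-en-2-yl)-2,3-dihydrofuran-3-carboxylate | CC(C)(C)[Si](C)(C)OC(=O)[C@H]1C(C(=C)C(OC)OC)=C(O[Si](C)(C)C(C)(C)C)O[C@@H]1c1ccc(OCc2ccccc2)c(OCc2ccccc2)c1
F3 | step 6 | (2S,3S)-7-acetyl-2-[3,4-bis(benzyloxy)phenyl]-4-(dimethoxymethyl)-2,3-dihydro-1-benzofuran-3-carboxylic acid | OC(=O)[C@H]1c2c(C(OC)OC)ccc(C(C)=O)c2O[C@@H]1c1ccc(OCc2ccccc2)c(OCc2ccccc2)c1
F4 | step 8 | methyl (2S,3S)-2-[3,4-bis(benzyloxy)phenyl]-4-(dimethoxymethyl)-7-formyl-2,3-dihydro-1-benzofuran-3-carboxylate | COC(=O)[C@H]1c2c(C(OC)OC)ccc(C=O)c2O[C@@H]1c1ccc(OCc2ccccc2)c(OCc2ccccc2)c1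
F5 | step 8 | methyl (2S,3S)-2-[3,4-bis(benzyloxy)phenyl]-4-(dimethoxymethyl)-7-(formyloxy)-2,3-dihydro-1-benzofuran-3-carboxylate | COC(=O)[C@H]1c2c(C(OC)OC)ccc(OC=O)c2O[C@@H]1c1ccc(OCc2ccccc2)c(OCc2ccccc2)c1
F6 | step 13 | benzyl (2R)-3-[3,4-bis(benzyloxy)phenyl]-2-{[(triphenyl-λ5-phosphanylidene)acetyl]oxy}propanoate | O=C(C=P(c1ccccc1)(c1ccccc1)c1ccccc1)O[C@H](Cc1ccc(OCc2ccccc2)c(OCc2ccccc2)c1)C(=O)OCc1ccccc1
F7 | step 14 | methyl (2S,3S)-2-(3,4-dihydroxyphenyl)-4-(dimethoxymethyl)-7-hydroxy-2,3-dihydro-1-benzofuran-3-carboxylate | COC(=O)[C@H]1c2c(C(OC)OC)ccc(O)c2O[C@@H]1c1ccc(O)c(O)c1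
F8 | step 14 | methyl (2S,3S)-2-(3,4-dihydroxyphenyl)-4-formyl-7-hydroxy-2,3-dihydro-1-benzofuran-3-carboxylate | COC(=O)[C@H]1c2c(C=O)ccc(O)c2O[C@@H]1c1ccc(O)c(O)c1
F9 | step 14 | (2R)-2-[(carboxyacetyl)oxy]-3-(3,4-dihydroxyphenyl)propanoic acid | OC(=O)CC(=O)O[C@H](Cc1ccc(O)c(O)c1)C(=O)O
A1 | alternative 1 | tert-butyl ester and tetra-O-benzyl ether of the target with the 4-hydroxyl of the C2 aryl group free | COC(=O)[C@H]1c2c(/C=C/C(=O)O[C@H](Cc3ccc(OCc4ccccc4)c(OCc4ccccc4)c3)C(=O)OC(C)(C)C)ccc(OCc3ccccc3)c2O[C@@H]1c1ccc(O)c(OCc2ccccc2)c1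
A2 | alternative 1 | methyl (2E)-3-[3-(benzyloxy)-4-hydroxyphenyl]prop-2-enoate | COC(=O)/C=C/c1ccc(O)c(OCc2ccccc2)c1
A3 | alternative 1 | tert-butyl (2R)-2-{[(2E)-3-[4-(benzyloxy)-3-hydroxyphenyl]prop-2-enoyl]oxy}-3-[3,4-bis(benzyloxy)phenyl]propanoate | O=C(/C=C/c1ccc(OCc2ccccc2)c(O)c1)O[C@H](Cc1ccc(OCc2ccccc2)c(OCc2ccccc2)c1)C(=O)OC(C)(C)C
A4 | alternative 2 | methyl (2S,3S)-7-(benzyloxy)-2-[3,4-bis(benzyloxy)phenyl]-4-bromo-2,3-dihydro-1-benzofuran-3-carboxylate | COC(=O)[C@H]1c2c(Br)ccc(OCc3ccccc3)c2O[C@@H]1c1ccc(OCc2ccccc2)c(OCc2ccccc2)c1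
A5 | alternative 2 | (2S)-8-(benzyloxy)-2-[3,4-bis(benzyloxy)phenyl]-5-bromo-2,3-dihydro-4H-chromen-4-one | O=C1C[C@@H](c2ccc(OCc3ccccc3)c(OCc3ccccc3)c2)Oc2c(OCc3ccccc3)ccc(Br)c12
A6 | alternative 3 | methyl (2S,3S)-2-[3,4-bis(benzyloxy)phenyl]-4-[(tert-butyldimethylsilyloxy)methyl]-7-hydroxy-2,3-dihydro-1-benzofuran-3-carboxylate | COC(=O)[C@H]1c2c(CO[Si](C)(C)C(C)(C)C)ccc(O)c2O[C@@H]1c1ccc(OCc2ccccc2)c(OCc2ccccc2)c1
A7 | alternative 3 | methyl (2R,3S)-3-[3,4-bis(benzyloxy)phenyl]-2-{3-[(tert-butyldimethylsilyloxy)methyl]furan-2-yl}-3-(ethynyloxy)propanoate | COC(=O)[C@@H](c1occc1CO[Si](C)(C)C(C)(C)C)[C@H](OC#C)c1ccc(OCc2ccccc2)c(OCc2ccccc2)c1
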